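**Plan**

1. Retrosynthesis: the acetates and the C10 ketone go back to a 14-membered alkyne diol (C10≡C11, OH at C5 and C13). The ring bond C6–C7 is then cut to an open chain with a phenyl sulfone at C7 and a terminal C5–C6 oxirane. Further cuts are C4–C5 (C5 and C6 grafted onto a methyl ketone), C12–C13 (keto aldehyde plus propargylic mesylate) and C9–C10 (acetylide plus iodide).
2. Enabling feature: the C5 oxygen sits on the carbon next to C6, so O–C5–C6 can be stored as an oxirane whose CH2 is the electrophile, and C7 is made nucleophilic by a temporary PhSO2 group. The 1,4-related C10 ketone and C13 oxygen are stored as a C10≡C11 homopropargylic alcohol, which is inert to carbanions and is released later by hydroxyl-directed 5-endo hydration.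
3. Forward: fragment C7–C12 (steps 1–5); limonene oxide to the keto aldehyde C13–C14–C1–C2–C3–C4 (step 6); union at C12–C13 (step 7); extension to C5 and C6 at the ketone (steps 9–12). The only ring, the 14-membered carbocycle, closes in step 13, followed by desulfonylation, alkyne hydration and acetylation.
4. Stereochemistry: C1 from (4S)-limonene oxide; C8 from (R)-3-bromo-2-methylpropan-1-ol; C12 from (S)-but-3-yn-2-ol by chirality transfer; C13 relayed from C12 (anti addition, then Mitsunobu inversion); C4 and C5 by two organocatalytic steps under catalyst control. The ring closure carries C5 over unchanged.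

Key step: step 13

Remark: locants C1–C14 follow the target ring from the isopropenyl-bearing carbon C1 through C2, C3, C4 (Me), C5 (OAc), C6, C7, C8 (Me), C9, C10 (C=O), C11, C12 (Me), C13 (OAc), C14; in these locants the target is 1S,4R,5S,8S,12R,13R. The mesylate and catalyst enantiomers named are those that the accepted transition-state models predict for the configurations drawn; they are assignments by model, not verified facts.

**Route**

Step 1
Reactants: 1 (R)-3-bromo-2-methylpropan-1-ol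
Product: 2 (R)-2-methyl-3-(phenylsulfanyl)propan-1-ol
Conditions: PhSH, K2CO3, DMF, 50 °C
Reagents that add atoms: thiophenol, Sc1ccccc1
Why: SN2 thioether formation at the primary bromide leaves the C8 stereocentre untouched, and a sulfide is carried at this stage because, unlike a sulfone, it has no acidic α-hydrogen in step 3.

Step 2
Reactants: 2 (R)-2-methyl-3-(phenylsulfanyl)propan-1-ol
Product: 3 [(2S)-3-iodo-2-methylpropyl]sulfanylbenzene
Conditions: I2, PPh3, imidazole, CH2Cl2, 0 °C to rt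
Reagents that add atoms: iodine, [I][I]
Why: Appel-type iodination turns the primary alcohol into the iodide without touching the stereocentre.

Step 3
Reactants: 3 [(2S)-3-iodo-2-methylpropyl]sulfanylbenzene; 4 (S)-but-3-yn-2-ol
Product: 6 (2S,6R)-6-methyl-7-(phenylsulfanyl)hept-3-yn-2-ol, via dilithium alkynolate 5 (not isolated)
Conditions: 4 (1.5 equiv), n-BuLi (3.0 equiv), THF, −78 to 0 °C; then 3, DMPU, 0 °C to rt
Reagents that add atoms: none
Why: acetylide alkylation of the C,O-dianion forms C9–C10 at carbon, the alkoxide being the poorer nucleophile, and neither stereocentre takes part.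

Step 4
Reactants: 6 (2S,6R)-6-methyl-7-(phenylsulfanyl)hept-3-yn-2-ol
Product: 7 (2S,6R)-6-methyl-7-(phenylsulfonyl)hept-3-yn-2-ol
Conditions: mCPBA (2.2 equiv), NaHCO3, CH2Cl2, 0 °C to rt
Reagents that add atoms: mCPBA, O=C(OO)c1cccc(Cl)c1
Why: peracid oxidation of sulfide to sulfone is far faster than any reaction of the alkyne and is done here, before an alkene is present.

Step 5
Reactants: 7 (2S,6R)-6-methyl-7-(phenylsulfonyl)hept-3-yn-2-ol
Product: 8 (2S,6R)-6-methyl-7-(phenylsulfonyl)hept-3-yn-2-yl methanesulfonate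
Conditions: MsCl, Et3N, CH2Cl2, −78 to −20 °C
Reagents that add atoms: methanesulfonyl chloride, CS(=O)(=O)Cl
Why: O-sulfonylation (mesylation) with retention gives the propargylic electrophile for step 7.

Step 6
Reactants: 9 (4S)-limonene 1,2-oxide (cis/trans mixture at the oxirane)
Product: 11 (3S)-6-oxo-3-(prop-1-en-2-yl)heptanal, via menthene diol 10 (not isolated)
Conditions: H5IO6, THF–H2O, 0 °C to rt
Reagents that add atoms: water, O
Why: epoxide hydrolysis followed by Malaprade glycol cleavage opens the six-membered ring to the C13 aldehyde and the C4 methyl ketone, while the isopropenyl group and the C1 stereocentre (α to neither carbonyl) are untouched.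

Step 7
Reactants: 11 (3S)-6-oxo-3-(prop-1-en-2-yl)heptanal; 8 (2S,6R)-6-methyl-7-(phenylsulfonyl)hept-3-yn-2-yl methanesulfonate
Product: 13 (5S,7S,8R,12R)-7-hydroxy-8,12-dimethyl-13-(phenylsulfonyl)-5-(prop-1-en-2-yl)tridec-9-yn-2-one, via allenylzinc 12 (not isolated)
Conditions: 8 (1.3 equiv), Pd(OAc)2 (5 mol%), PPh3 (5 mol%), Et2Zn (3 equiv), THF, −78 to −20 °C
Reagents that add atoms: none
Why: in this Marshall–Tamaru propargylation zerovalent palladium ionises the mesylate anti (SN2′), transmetalation gives the chiral allenylzinc, and this adds to the aldehyde (faster than to the methyl ketone) through a cyclic SE2′ transition state, so that C12 is set R by chirality transfer with net inversion at the mesylate carbon and C13 is relayed from it as the anti (S) alcohol.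

Step 8
Reactants: 13 (5S,7S,8R,12R)-7-hydroxy-8,12-dimethyl-13-(phenylsulfonyl)-5-(prop-1-en-2-yl)tridec-9-yn-2-one
Product: 15 (5S,7R,8R,12R)-7-hydroxy-8,12-dimethyl-13-(phenylsulfonyl)-5-(prop-1-en-2-yl)tridec-9-yn-2-one, via 4-nitrobenzoate 14 (not isolated)
Conditions: 4-O2NC6H4CO2H, PPh3, DIAD, toluene, 0 °C to rt; then K2CO3, MeOH, rt
Reagents that add atoms: 4-nitrobenzoic acid, O=C(O)c1ccc(cc1)[N+](=O)[O-]
Why: the Mitsunobu reaction inverts C13 by SN2 displacement of the oxyphosphonium group by the carboxylate, and methanolysis of the ester then frees the syn alcohol with the C12/C13 relationship of the target.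

Step 9
Reactants: 15 (5S,7R,8R,12R)-7-hydroxy-8,12-dimethyl-13-(phenylsulfonyl)-5-(prop-1-en-2-yl)tridec-9-yn-2-one
Product: 16 (6S,8R,9R,13R)-8-hydroxy-3,9,13-trimethyl-14-(phenylsulfonyl)-6-(prop-1-en-2-yl)tetradec-2-en-10-ynenitrile (2E/2Z mixture)
Conditions: (EtO)2P(O)CH2CN, NaH (phosphonate anion preformed), THF, 0 °C to rt
Reagents that add atoms: diethyl cyanomethylphosphonate, CCOP(=O)(CC#N)OCC
Why: Horner–Wadsworth–Emmons olefination of the methyl ketone adds C5 and C6, the phosphonate anion is too weak a base to touch the sulfone, and the E/Z mixture is acceptable because step 11 is stereoconvergent.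

Step 10
Reactants: 16 (6S,8R,9R,13R)-8-hydroxy-3,9,13-trimethyl-14-(phenylsulfonyl)-6-(prop-1-en-2-yl)tetradec-2-en-10-ynenitrile
Product: 17 (6S,8R,9R,13R)-8-hydroxy-3,9,13-trimethyl-14-(phenylsulfonyl)-6-(prop-1-en-2-yl)tetradec-2-en-10-ynal (2E/2Z mixture)
Conditions: i-Bu2AlH (3 equiv), toluene, −78 °C; then aq. tartaric acid, 0 °C
Reagents that add atoms: water, O
Why: nitrile-to-aldehyde reduction stops at the aluminium aldimine, which is hydrolysed on work-up to the enal, the alkyne and the sulfone being inert at this temperature.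

Step 11
Reactants: 17 (6S,8R,9R,13R)-8-hydroxy-3,9,13-trimethyl-14-(phenylsulfonyl)-6-(prop-1-en-2-yl)tetradec-2-en-10-ynal
Product: 18 (3R,6S,8R,9R,13R)-8-hydroxy-3,9,13-trimethyl-14-(phenylsulfonyl)-6-(prop-1-en-2-yl)tetradec-10-ynal
Conditions: (R)-2-tert-butyl-3-methylimidazolidin-4-one·Cl3CCO2H (20 mol%), diethyl 2,6-dimethyl-1,4-dihydropyridine-3,5-dicarboxylate (Hantzsch ester, 1.2 equiv), CHCl3, −30 °C
Reagents that add atoms: none
Why: in this organocatalytic iminium transfer hydrogenation the Hantzsch ester delivers hydride to the unshielded face of the iminium ion, whose E and Z forms interconvert, so both enal isomers should converge on the C4 (R) methyl stereocentre under catalyst control.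

Step 12
Reactants: 18 (3R,6S,8R,9R,13R)-8-hydroxy-3,9,13-trimethyl-14-(phenylsulfonyl)-6-(prop-1-en-2-yl)tetradec-10-ynal
Product: 21 (2R,3R,6S,8R,9R,13R)-1,2-epoxy-3,9,13-trimethyl-14-(phenylsulfonyl)-6-(prop-1-en-2-yl)tetradec-10-yn-8-ol, via chloro aldehyde 19 (not isolated), via chlorohydrin 20 (not isolated)
Conditions: NCS, (2R,5R)-2,5-diphenylpyrrolidine (10 mol%), CH2Cl2, 0 °C to rt; then NaBH4, MeOH, 0 °C; then KOH, EtOH–H2O, rt
Reagents that add atoms: none
Why: enamine-catalysed α-chlorination sets C5 as the chloride syn to the C4 methyl under catalyst control, reduction gives the chlorohydrin, and Williamson-type closure by the C6 alkoxide inverts C5 to the oxirane that has the C4/C5 anti relationship of the target.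

Step 13
Reactants: 21 (2R,3R,6S,8R,9R,13R)-1,2-epoxy-3,9,13-trimethyl-14-(phenylsulfonyl)-6-(prop-1-en-2-yl)tetradec-10-yn-8-ol
Product: 23 (1S,4R,5S,8R,12R,13R)-4,8,12-trimethyl-7-(phenylsulfonyl)-1-(prop-1-en-2-yl)cyclotetradec-10-yne-5,13-diol (both C7 epimers), via dilithio epoxy sulfone 22 (not isolated)
Conditions: n-BuLi (2.2 equiv), THF, 0.002 M, −78 °C; then DMPU, −78 to 40 °C; H2O
Reagents that add atoms: none
Why: n-BuLi removes the C13 hydroxyl proton and then the C7 hydrogen α to the sulfone, and on warming the C7 carbanion attacks the unsubstituted oxirane carbon C6 in an SN2 step, forming the C6–C7 bond and releasing the C5 alkoxide. The closest known reaction type is the intramolecular opening of an epoxide by a sulfur-stabilised carbanion, which has been used to close 14-membered cembrane rings. The carbocycle closes in the 14-endo mode with respect to the oxirane (both oxirane carbons end up in the new ring), whereas the 13-exo alternative would need attack at the substituted carbon C5. C5 keeps its configuration because its C–O bond is not broken, and the new stereocentre at C7 is uncontrolled and is erased in step 14. The step needs ring closure to beat intermolecular alkylation (high dilution), attack at C6 and not C5 (primary against secondary α-branched carbon), and a chain free of other electrophiles or acidic C–H bonds, which the alkyne mask for the C10 ketone and the absence of any carbonyl group secure; the C13 alkoxide is a spectator because it could reach the oxirane only through a ten-membered ring.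

Step 14
Reactants: 23 (1S,4R,5S,8R,12R,13R)-4,8,12-trimethyl-7-(phenylsulfonyl)-1-(prop-1-en-2-yl)cyclotetradec-10-yne-5,13-diol
Product: 24 (1S,4R,5S,8S,12R,13R)-4,8,12-trimethyl-1-(prop-1-en-2-yl)cyclotetradec-10-yne-5,13-diol
Conditions: Na/Hg (6% Na), Na2HPO4, MeOH–THF, −20 to 0 °C
Reagents that add atoms: none
Why: Julia-type reductive desulfonylation by single-electron C–S cleavage removes the activating group without touching the isolated alkyne or the isopropenyl group, and the C5 hydroxyl is γ, not β, to the sulfone, so no elimination can follow.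

Step 15
Reactants: 24 (1S,4R,5S,8S,12R,13R)-4,8,12-trimethyl-1-(prop-1-en-2-yl)cyclotetradec-10-yne-5,13-diol
Product: 26 (1S,4R,5S,8S,12R,13R)-5,13-dihydroxy-4,8,12-trimethyl-1-(prop-1-en-2-yl)cyclotetradecan-10-one, via bridged dihydrofuran 25 (not isolated)
Conditions: Ph3PAuCl (5 mol%), AgOTf (5 mol%), THF–H2O (10:1), rt; then TsOH·H2O (cat.)
Reagents that add atoms: water, O
Why: gold-catalysed 5-endo-dig hydroalkoxylation of the homopropargylic C13 alcohol onto C10 and hydrolysis of the resulting enol ether (hydroxyl-directed alkyne hydration) should place the ketone at C10 only, since attack at C11 would need a four-membered ring and the C5 hydroxyl is too remote.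

Step 16
Reactants: 26 (1S,4R,5S,8S,12R,13R)-5,13-dihydroxy-4,8,12-trimethyl-1-(prop-1-en-2-yl)cyclotetradecan-10-one
Product: 27 (3R,4R,6S,9R,10S,13S)-4,10-diacetoxy-3,9,13-trimethyl-6-(prop-1-en-2-yl)cyclotetradecan-1-one (CNP0328624.1)
Conditions: Ac2O, pyridine, DMAP (cat.), CH2Cl2, rt
Reagents that add atoms: acetic anhydride, CC(=O)OC(C)=O
Why: DMAP-catalysed acylation esterifies both secondary alcohols and draws the γ-hydroxy ketone out of any hemiketal equilibrium, and no stereocentre is α to the ketone, so none can epimerise.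

**Compound list**

1 | (R)-3-bromo-2-methylpropan-1-ol | OC[C@@H](C)CBr | starting material
2 | (R)-2-methyl-3-(phenylsulfanyl)propan-1-ol | OC[C@@H](C)CSc1ccccc1 | intermediate
3 | [(2S)-3-iodo-2-methylpropyl]sulfanylbenzene | IC[C@@H](C)CSc1ccccc1 | intermediate
4 | (S)-but-3-yn-2-ol | C[C@H](O)C#C | starting material
5 | dilithium salt of 4 (alkoxide and acetylide) | C[C@H]([O-])C#[C-].[Li+].[Li+] | intermediate
6 | (2S,6R)-6-methyl-7-(phenylsulfanyl)hept-3-yn-2-ol | C[C@H](O)C#CC[C@@H](C)CSc1ccccc1 | intermediate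
7 | (2S,6R)-6-methyl-7-(phenylsulfonyl)hept-3-yn-2-ol | C[C@H](O)C#CC[C@@H](C)CS(=O)(=O)c1ccccc1 | intermediate
8 | (2S,6R)-6-methyl-7-(phenylsulfonyl)hept-3-yn-2-yl methanesulfonate | C[C@H](OS(C)(=O)=O)C#CC[C@@H](C)CS(=O)(=O)c1ccccc1 | intermediate
9 | (4S)-limonene 1,2-oxide, (4S)-1-methyl-4-(prop-1-en-2-yl)-7-oxabicyclo[4.1.0]heptane, cis/trans mixture | CC12OC1C[C@H](CC2)C(C)=C | starting material
10 | (4S)-1-methyl-4-(prop-1-en-2-yl)cyclohexane-1,2-diol | CC1(O)C(O)C[C@H](CC1)C(C)=C | intermediate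
11 | (3S)-6-oxo-3-(prop-1-en-2-yl)heptanal | C=C(C)[C@H](CC=O)CCC(C)=O | intermediate
12 | ethyl{(aR)-1-[(2R)-2-methyl-3-(phenylsulfonyl)propyl]buta-1,2-dien-1-yl}zinc | CC[Zn]C(C[C@@H](C)CS(=O)(=O)c1ccccc1)=[C@]=C([H])C | intermediate
13 | (5S,7S,8R,12R)-7-hydroxy-8,12-dimethyl-13-(phenylsulfonyl)-5-(prop-1-en-2-yl)tridec-9-yn-2-one (C12/C13 anti) | C=C(C)[C@H](C[C@H](O)[C@H](C)C#CC[C@@H](C)CS(=O)(=O)c1ccccc1)CCC(C)=O | intermediate
14 | (5S,7R,8R,12R)-8,12-dimethyl-2-oxo-13-(phenylsulfonyl)-5-(prop-1-en-2-yl)tridec-9-yn-7-yl 4-nitrobenzoate | C=C(C)[C@H](C[C@@H](OC(=O)c1ccc(cc1)[N+](=O)[O-])[C@H](C)C#CC[C@@H](C)CS(=O)(=O)c1ccccc1)CCC(C)=O | intermediate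
15 | (5S,7R,8R,12R)-7-hydroxy-8,12-dimethyl-13-(phenylsulfonyl)-5-(prop-1-en-2-yl)tridec-9-yn-2-one (C12/C13 syn) | C=C(C)[C@H](C[C@@H](O)[C@H](C)C#CC[C@@H](C)CS(=O)(=O)c1ccccc1)CCC(C)=O | intermediate
16 | (6S,8R,9R,13R)-8-hydroxy-3,9,13-trimethyl-14-(phenylsulfonyl)-6-(prop-1-en-2-yl)tetradec-2-en-10-ynenitrile, 2E/2Z mixture | C=C(C)[C@H](C[C@@H](O)[C@H](C)C#CC[C@@H](C)CS(=O)(=O)c1ccccc1)CCC(C)=CC#N | intermediate
17 | (6S,8R,9R,13R)-8-hydroxy-3,9,13-trimethyl-14-(phenylsulfonyl)-6-(prop-1-en-2-yl)tetradec-2-en-10-ynal, 2E/2Z mixture | C=C(C)[C@H](C[C@@H](O)[C@H](C)C#CC[C@@H](C)CS(=O)(=O)c1ccccc1)CCC(C)=CC=O | intermediate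
18 | (3R,6S,8R,9R,13R)-8-hydroxy-3,9,13-trimethyl-14-(phenylsulfonyl)-6-(prop-1-en-2-yl)tetradec-10-ynal | C=C(C)[C@H](C[C@@H](O)[C@H](C)C#CC[C@@H](C)CS(=O)(=O)c1ccccc1)CC[C@@H](C)CC=O | intermediate
19 | (2S,3R,6S,8R,9R,13R)-2-chloro-8-hydroxy-3,9,13-trimethyl-14-(phenylsulfonyl)-6-(prop-1-en-2-yl)tetradec-10-ynal | C=C(C)[C@H](C[C@@H](O)[C@H](C)C#CC[C@@H](C)CS(=O)(=O)c1ccccc1)CC[C@@H](C)[C@H](Cl)C=O | intermediate
20 | (2S,3R,6S,8R,9R,13R)-2-chloro-3,9,13-trimethyl-14-(phenylsulfonyl)-6-(prop-1-en-2-yl)tetradec-10-yne-1,8-diol | C=C(C)[C@H](C[C@@H](O)[C@H](C)C#CC[C@@H](C)CS(=O)(=O)c1ccccc1)CC[C@@H](C)[C@H](Cl)CO | intermediate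
21 | (2R,3R,6S,8R,9R,13R)-1,2-epoxy-3,9,13-trimethyl-14-(phenylsulfonyl)-6-(prop-1-en-2-yl)tetradec-10-yn-8-ol | C=C(C)[C@H](C[C@@H](O)[C@H](C)C#CC[C@@H](C)CS(=O)(=O)c1ccccc1)CC[C@@H](C)[C@@H]1CO1 | intermediate
22 | dilithio derivative of 21 (C13 alkoxide and C7 α-sulfonyl carbanion) | C=C(C)[C@H](C[C@@H]([O-])[C@H](C)C#CC[C@@H](C)[CH-]S(=O)(=O)c1ccccc1)CC[C@@H](C)[C@@H]1CO1.[Li+].[Li+] | intermediate
23 | (1S,4R,5S,8R,12R,13R)-4,8,12-trimethyl-7-(phenylsulfonyl)-1-(prop-1-en-2-yl)cyclotetradec-10-yne-5,13-diol, both C7 epimers | C=C(C)[C@H]1CC[C@@H](C)[C@@H](O)CC(S(=O)(=O)c2ccccc2)[C@H](C)CC#C[C@@H](C)[C@H](O)C1 | intermediate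
24 | (1S,4R,5S,8S,12R,13R)-4,8,12-trimethyl-1-(prop-1-en-2-yl)cyclotetradec-10-yne-5,13-diol | C=C(C)[C@H]1CC[C@@H](C)[C@@H](O)CC[C@H](C)CC#C[C@@H](C)[C@H](O)C1 | intermediate
25 | bridged 2,3-dihydrofuran of 24 (oxygen of C13 bonded to C10, C10=C11 enol ether, C5 hydroxyl free) | C=C(C)[C@H]1CC[C@@H](C)[C@@H](O)CC[C@H](C)CC2=C[C@@H](C)[C@H](O2)C1 | intermediate
26 | (1S,4R,5S,8S,12R,13R)-5,13-dihydroxy-4,8,12-trimethyl-1-(prop-1-en-2-yl)cyclotetradecan-10-one | C=C(C)[C@H]1CC[C@@H](C)[C@@H](O)CC[C@H](C)CC(=O)C[C@@H](C)[C@H](O)C1 | intermediate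
27 | (3R,4R,6S,9R,10S,13S)-4,10-diacetoxy-3,9,13-trimethyl-6-(prop-1-en-2-yl)cyclotetradecan-1-one (CNP0328624.1) | C=C(C)[C@H]1CC[C@@H](C)[C@@H](OC(C)=O)CC[C@H](C)CC(=O)C[C@@H](C)[C@H](OC(C)=O)C1 | target

**Step count and risks**

Total step count: 16. Longest linear sequence: 15 steps (steps 1–5, then 7–16, from compound 1).

Step 13 (ring closure). The 14-membered closure may be too slow at high dilution, so that oligomerisation or base-induced isomerisation of the oxirane to an allylic alcohol takes over. The fallback sets out from 21 and comes back at 23; it replaces the oxirane by a primary iodide as the electrophile. LiI/AcOH in THF opens 21 at C6 to the iodohydrin F1, and TESOTf/2,6-lutidine gives the bis(triethylsilyl) ether F2. LiN(i-Pr)2 in THF–DMPU at high dilution generates the α-sulfonyl carbanion F3 (not isolated), which closes the ring by intramolecular SN2 alkylation at C6 to the macrocyclic bis(silyl ether) F4. HF·pyridine then removes both silyl groups and gives 23.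

Step 8 (inversion at C13). Elimination to an enyne or incomplete inversion may occur at the hindered, β-branched carbinol. The fallback sets out from 3 and 11 and comes back at 15; it makes the syn alcohol directly instead of by inversion. The dianion F5 of commercial (R)-but-3-yn-2-ol (n-BuLi, THF) is alkylated with 3 to the alkynol F6, and MsCl/Et3N gives the mesylate F7. Bu3SnLi/CuBr·SMe2 (anti SN2′) gives the allenylstannane F8. BF3·OEt2-promoted addition of F8 to 11 through an open, antiperiplanar SE2′ transition state should give the syn hydroxy sulfide F9, and (NH4)6Mo7O24/H2O2 in EtOH oxidises sulfur only and gives 15.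

Step 12 (C5 stereocentre and oxirane). Facial selectivity in the chlorination of the β-branched aldehyde may be low, or the α-chloro aldehyde may epimerise before reduction. The fallback sets out from 18 and comes back at 21; it introduces oxygen with retention instead of chlorine with inversion. L-Proline-catalysed α-aminoxylation with nitrosobenzene gives the anilinooxy aldehyde F10 (not isolated), and NaBH4 gives the anilinooxy alcohol F11. CuSO4·5H2O in MeOH cleaves the N–O bond to the triol F12. Bu2SnO (cat.)/TsCl/Et3N sulfonylates the primary hydroxyl of the 1,2-diol to the tosylate F13, and K2CO3 in MeOH closes the oxirane 21.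

Further compounds
F1 | step 13 | iodohydrin of 21: (2R,3R,6S,8R,9R,13R)-1-iodo-3,9,13-trimethyl-14-(phenylsulfonyl)-6-(prop-1-en-2-yl)tetradec-10-yne-2,8-diol | C=C(C)[C@H](C[C@@H](O)[C@H](C)C#CC[C@@H](C)CS(=O)(=O)c1ccccc1)CC[C@@H](C)[C@@H](O)CI
F2 | step 13 | bis(triethylsilyl) ether of F1 | C=C(C)[C@H](C[C@@H](O[Si](CC)(CC)CC)[C@H](C)C#CC[C@@H](C)CS(=O)(=O)c1ccccc1)CC[C@@H](C)[C@@H](O[Si](CC)(CC)CC)CI
F3 | step 13 | lithium α-sulfonyl carbanion of F2 | C=C(C)[C@H](C[C@@H](O[Si](CC)(CC)CC)[C@H](C)C#CC[C@@H](C)[CH-]S(=O)(=O)c1ccccc1)CC[C@@H](C)[C@@H](O[Si](CC)(CC)CC)CI.[Li+]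
F4 | step 13 | bis(triethylsilyl) ether of 23 (both C7 epimers) | C=C(C)[C@H]1CC[C@@H](C)[C@@H](O[Si](CC)(CC)CC)CC(S(=O)(=O)c2ccccc2)[C@H](C)CC#C[C@@H](C)[C@H](O[Si](CC)(CC)CC)C1
F5 | step 8 | dilithium salt of (R)-but-3-yn-2-ol (alkoxide and acetylide) | C[C@@H]([O-])C#[C-].[Li+].[Li+]
F6 | step 8 | (2R,6R)-6-methyl-7-(phenylsulfanyl)hept-3-yn-2-ol | C[C@@H](O)C#CC[C@@H](C)CSc1ccccc1
F7 | step 8 | (2R,6R)-6-methyl-7-(phenylsulfanyl)hept-3-yn-2-yl methanesulfonate | C[C@@H](OS(C)(=O)=O)C#CC[C@@H](C)CSc1ccccc1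
F8 | step 8 | tributyl{(aS)-1-[(2R)-2-methyl-3-(phenylsulfanyl)propyl]buta-1,2-dien-1-yl}stannane | CCCC[Sn](CCCC)(CCCC)C(C[C@@H](C)CSc1ccccc1)=[C@@]=C([H])C
F9 | step 8 | (5S,7R,8R,12R)-7-hydroxy-8,12-dimethyl-13-(phenylsulfanyl)-5-(prop-1-en-2-yl)tridec-9-yn-2-one | C=C(C)[C@H](C[C@@H](O)[C@H](C)C#CC[C@@H](C)CSc1ccccc1)CCC(C)=O
F10 | step 12 | (2R,3R,6S,8R,9R,13R)-2-(anilinooxy)-8-hydroxy-3,9,13-trimethyl-14-(phenylsulfonyl)-6-(prop-1-en-2-yl)tetradec-10-ynal | C=C(C)[C@H](C[C@@H](O)[C@H](C)C#CC[C@@H](C)CS(=O)(=O)c1ccccc1)CC[C@@H](C)[C@@H](ONc1ccccc1)C=O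
F11 | step 12 | (2R,3R,6S,8R,9R,13R)-2-(anilinooxy)-3,9,13-trimethyl-14-(phenylsulfonyl)-6-(prop-1-en-2-yl)tetradec-10-yne-1,8-diol | C=C(C)[C@H](C[C@@H](O)[C@H](C)C#CC[C@@H](C)CS(=O)(=O)c1ccccc1)CC[C@@H](C)[C@@H](ONc1ccccc1)CO
F12 | step 12 | (2R,3R,6S,8R,9R,13R)-3,9,13-trimethyl-14-(phenylsulfonyl)-6-(prop-1-en-2-yl)tetradec-10-yne-1,2,8-triol | C=C(C)[C@H](C[C@@H](O)[C@H](C)C#CC[C@@H](C)CS(=O)(=O)c1ccccc1)CC[C@@H](C)[C@@H](O)CO
F13 | step 12 | primary 4-methylbenzenesulfonate of F12 (C1 tosylate, C2 and C8 hydroxyls free) | C=C(C)[C@H](C[C@@H](O)[C@H](C)C#CC[C@@H](C)CS(=O)(=O)c1ccccc1)CC[C@@H](C)[C@@H](O)COS(=O)(=O)c1ccc(C)cc1
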